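The rate constants are assumed; what happens was integrated by code.

Take 2.4, the equilibrium constant of the linking step times the first end groups charged, and read this flask from it.

    first end groups + second end groups ⇌ links (K1 = 16 M⁻¹, k1 = 0.025 M⁻¹ s⁻¹)
    2 first end groups → self-condensation product (k2 = 4.4 × 10⁻⁵ M⁻¹ s⁻¹)

first end groups 0.15 M; second end groups 0.980 equiv; time 2.0 h

- average number of monomer units in a chain (unreacted monomers counted as chains of one) at 2.0 h
- part of the first end groups that has reacted at 2.0 h

- in percentages every species weighs as the first end groups in it: one self-condensation product counts as two
- for a step with 2 of a species take k times the square, and two of it per event
- each molecule carries two end groups: a chain counts once for every two ends that are left, dead ends included; the units are half of the end groups of the two monomers charged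
- a link that another step uses up counts as cut, two dead ends; so do two ends of one kind that react with each other
- what has gone from first end groups into another species counts as reacted, even if it can come back
- run time (flask): 2.0 h

Check the clock first. The forward half-life of first end groups, the way back not counted, is 0.052 h against 2.0 h, so treat the linking step as balanced at the asked time. Set self-condensation aside for a first reckoning, and put its cost back afterwards.

Now work with what is left, not with what is made. Let u be the part of the first end groups charged that stands free. Each link took one end of each kind, so [links] is the rest of the charge. The second end groups, the limiting reagent, were charged short, so in this first reckoning [second end groups] stays 0.00300 M below [first end groups]. Put this into the balance [links] = K [first end groups] [second end groups] and divide by the charge: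

1 − u = 2.4 · u · (u − 2.00%)

u = 47.7%

This u, the fraction left, gives both answers. The reacted part is its complement:

c = 1 − u = 52.3%

Every chain has two ends, so dp is the end groups charged over the end groups left:

dp = 0.297 M / 0.140 M = 2.12

Now put the cost back. Self-condensation has no way back, so a balanced linking step does not stop it. Held at this [first end groups], it takes 2 k [first end groups] [first end groups] t = 2.16% of the first end groups charged by 2.0 h. That is more than the 2.00% by which the second end groups were charged short, so take my c and dp as the values of the balance without this drain.

The forecast puts c at 53.7%, above my 52.3%, and dp at 2.08, below my 2.12, since the slow self-condensation “adds a small dead-end count to the chain tally”.

The flask gives dp 2.09 and c 53.8%. Its first end groups stand at 48.4% after 0.200 h and at 46.2% after 2.00 h, against a fraction left of 47.7%, with 2.23% in self-condensation product against my 2.16%. Now thin the charge to 0.037 M of first end groups, with the same equivalents. The constant times the charge falls to 0.592, and the same balance gives a fraction left of 71.0%. That thinner flask holds 70.0% of its first end groups free after 2.00 h.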